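**Retrosynthetic overview**
- The target is a cembrane with one 14-membered carbocycle (C1–C14) and no other ring. The enabling feature is the C14 acetoxy methine bonded directly to C1, which carries the isopropenyl group C15(=C16)C17. This anti branched homoallylic alcohol is the retron of a γ-selective allylmetal addition to an aldehyde, and C12=C13 makes that aldehyde an enal.
- Key disconnection C1–C14: intramolecular Cr(II) allylation of the acyclic bromo-enal 25 (one stereocentre, C9) closes the ring, sets C1 and C14, and creates the isopropenyl group by allylic transposition.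
- 25 comes from three fragments. C11–C12 is made by B-alkyl Suzuki coupling with the (Z)-iodide 19 (C12–C14 and C20, from but-2-yne-1,4-diol). C6–C7 and C8–CH3 are made in one pot by anti-carbomagnesiation/allylation of (S)-pent-1-en-4-yn-3-ol 12 (C7–C11) with MeMgBr and the bromide 6 (C1–C6, C15–C18, from geranyl acetate).
- Ring order: no ring exists before step 16; the macrocycle is the first and last ring formed. The endgame removes three silyl ethers in order of lability (TES, then primary TBS, then secondary TBS) with one diacetylation in between.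

Key step: step 16

Remark: cembrane numbering is used throughout (C1 bears the isopropenyl group, C14 is the oxygenated ring carbon next to it, C18/C19 are the methyls on C4/C8, C20 is the CH2O carbon on C12). The target is read as (1R,9S,14S,4E,7Z,12E). Geranyl acetate, trimethylsilylacetylene, acrolein and but-2-yne-1,4-diol are taken as the commercial starting materials.

**Route**

Step 1
Reactants: 1 geranyl acetate [(2E)-3,7-dimethylocta-2,6-dien-1-yl acetate]
Product: 2 (2E,6E)-8-hydroxy-3,7-dimethylocta-2,6-dien-1-yl acetate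
Conditions: SeO2 (cat.), t-BuOOH, salicylic acid (cat.), CH2Cl2, rt
Reagents that add atoms: selenium dioxide O=[Se]=O; tert-butyl hydroperoxide CC(C)(C)OO
Why: Catalytic SeO2 allylic oxidation (ene reaction, then [2,3]-sigmatropic shift) should hydroxylate the (E)-methyl group of the electron-richer terminal alkene, the alkene next to the acetate being deactivated.

Step 2
Reactants: 2 (2E,6E)-8-hydroxy-3,7-dimethylocta-2,6-dien-1-yl acetate
Product: 3 (2E,6E)-3,7-dimethyl-8-(triethylsilyloxy)octa-2,6-dien-1-yl acetate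
Conditions: TESCl, imidazole, CH2Cl2, 0 °C
Reagents that add atoms: chlorotriethylsilane CC[Si](Cl)(CC)CC
Why: Standard silylation of a primary allylic alcohol; the C16 oxygen receives the most labile of the three graded silyl ethers used in the route.

Step 3
Reactants: 3 (2E,6E)-3,7-dimethyl-8-(triethylsilyloxy)octa-2,6-dien-1-yl acetate
Product: 4 (2E,6E)-3,7-dimethyl-8-(triethylsilyloxy)octa-2,6-dien-1-ol
Conditions: DIBAL-H, CH2Cl2, −78 °C; Rochelle salt work-up
Reagents that add atoms: none
Why: Reductive cleavage of the acetate at low temperature should leave the triethylsilyl ether and both alkenes untouched.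

Step 4
Reactants: 4 (2E,6E)-3,7-dimethyl-8-(triethylsilyloxy)octa-2,6-dien-1-ol
Product: 6 [(2E,6E)-8-bromo-2,6-dimethylocta-2,6-dien-1-yl]oxy-triethylsilane, via (2E,6E)-3,7-dimethyl-8-(triethylsilyloxy)octa-2,6-dien-1-yl methanesulfonate 5 (not isolated)
Conditions: MsCl, Et3N, THF, −40 °C; then LiBr, −40 → 0 °C
Reagents that add atoms: lithium bromide [Li+].[Br-]
Why: Mesylation followed by SN2 displacement with bromide at low temperature should give the primary allylic bromide with the (E) geometry intact and without acid that would cleave the silyl ether.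

Step 5
Reactants: 7 trimethylsilylacetylene; 8 acrolein
Product: 10 rac-5-(trimethylsilyl)pent-1-en-4-yn-3-ol, via lithium (trimethylsilyl)acetylide 9 (not isolated)
Conditions: n-BuLi, THF, −78 °C; then 8, −78 °C; H2O
Reagents that add atoms: none
Why: A lithium acetylide adds 1,2 to the enal to give the racemic ethynyl vinyl carbinol.

Step 6
Reactants: 10 rac-5-(trimethylsilyl)pent-1-en-4-yn-3-ol
Product: 11 (S)-5-(trimethylsilyl)pent-1-en-4-yn-3-ol
Conditions: lipase (Burkholderia cepacia lipase or immobilised Candida antarctica lipase B), vinyl acetate, hexane, rt, run to slightly over 50% conversion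
Reagents that add atoms: none
Why: Enzymatic kinetic resolution by acyl transfer: by the empirical size rule for lipases (large silylethynyl, medium vinyl) the (R)-alcohol should be acetylated faster, so the (S)-alcohol, which becomes C9, is recovered and separated from the acetate.

Step 7
Reactants: 11 (S)-5-(trimethylsilyl)pent-1-en-4-yn-3-ol
Product: 12 (S)-pent-1-en-4-yn-3-ol
Conditions: K2CO3 (cat.), MeOH, 0 °C → rt
Reagents that add atoms: none
Why: Base-catalysed methanolysis of the alkynyl–silicon bond frees the terminal alkyne without touching the stereocentre.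

Step 8
Reactants: 12 (S)-pent-1-en-4-yn-3-ol; 6 [(2E,6E)-8-bromo-2,6-dimethylocta-2,6-dien-1-yl]oxy-triethylsilane
Product: 14 (3S,4Z,7E,11E)-4,8,12-trimethyl-13-(triethylsilyloxy)trideca-1,4,7,11-tetraen-3-ol, via (5S)-5-ethenyl-4-methyl-2,5-dihydro-1,2-oxamagnesole 13 (not isolated)
Conditions: MeMgBr (2.1 equiv), CuI (10 mol%), Et2O, −10 °C → rt; then 6, THF, −20 → 0 °C; aq. NH4Cl
Reagents that add atoms: methylmagnesium bromide C[Mg]Br
Why: Copper-catalysed anti-carbomagnesiation of the terminal propargylic alkoxide puts methyl on the internal alkyne carbon (C8) and magnesium on C7 trans to it, the five-membered chelate 13 fixing C7–Mg cis to C9; copper-catalysed SN2 coupling of this alkenylmagnesium with the primary allylic bromide then forms C6–C7 with retention at both alkenes, giving the skipped diene (4E,7Z in cembrane numbering) without touching C9.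

Step 9
Reactants: 14 (3S,4Z,7E,11E)-4,8,12-trimethyl-13-(triethylsilyloxy)trideca-1,4,7,11-tetraen-3-ol
Product: 15 tert-butyldimethyl{[(3S,4Z,7E,11E)-4,8,12-trimethyl-13-(triethylsilyloxy)trideca-1,4,7,11-tetraen-3-yl]oxy}silane
Conditions: TBSOTf, 2,6-lutidine, CH2Cl2, −78 °C
Reagents that add atoms: tert-butyldimethylsilyl trifluoromethanesulfonate CC(C)(C)[Si](C)(C)OS(=O)(=O)C(F)(F)F
Why: Silylation under buffered, non-acidic conditions protects the ionisable doubly allylic C9 alcohol as the most robust silyl ether of the route.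

Step 10
Reactants: 16 but-2-yne-1,4-diol
Product: 17 4-(tert-butyldimethylsilyloxy)but-2-yn-1-ol
Conditions: TBSCl (1 equiv), imidazole, THF, 0 °C, 16 in threefold excess
Reagents that add atoms: tert-butylchlorodimethylsilane CC(C)(C)[Si](C)(C)Cl
Why: Statistical monosilylation of a symmetric diol used in excess; the unreacted diol is removed by aqueous extraction.

Step 11
Reactants: 17 4-(tert-butyldimethylsilyloxy)but-2-yn-1-ol
Product: 19 (Z)-4-(tert-butyldimethylsilyloxy)-3-iodobut-2-en-1-ol, via the cyclic sodium alkenylalanate 18 (not isolated)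
Conditions: Red-Al, THF, 0 °C; then I2, −78 → 0 °C
Reagents that add atoms: iodine II
Why: Hydroxyl-directed trans-hydroalumination delivers hydride to the alkyne carbon next to the free carbinol (C13) and leaves aluminium on C12 in a five-membered alanate, so iodinolysis with retention gives the iodide with iodine cis to CH2OH; the low temperature suppresses 1,4-elimination of the silyloxy group.

Step 12
Reactants: 15 tert-butyldimethyl{[(3S,4Z,7E,11E)-4,8,12-trimethyl-13-(triethylsilyloxy)trideca-1,4,7,11-tetraen-3-yl]oxy}silane; 19 (Z)-4-(tert-butyldimethylsilyloxy)-3-iodobut-2-en-1-ol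
Product: 21 (2E,6S,7Z,10E,14E)-6-(tert-butyldimethylsilyloxy)-3-[(tert-butyldimethylsilyloxy)methyl]-7,11,15-trimethyl-16-(triethylsilyloxy)hexadeca-2,7,10,14-tetraen-1-ol, via the terminal B-alkyl-9-borabicyclo[3.3.1]nonane 20 (not isolated)
Conditions: 9-BBN, THF, rt; then aq. K3PO4, PdCl2(dppf) (cat.), AsPh3, DMF, rt
Reagents that add atoms: none
Why: 9-BBN hydroborates only the monosubstituted C10=C11 alkene at its terminal carbon, and B-alkyl Suzuki–Miyaura coupling with the alkenyl iodide forms C11–C12 with retention, which places C11 cis to C14 on the trisubstituted alkene.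

Step 13
Reactants: 21 (2E,6S,7Z,10E,14E)-6-(tert-butyldimethylsilyloxy)-3-[(tert-butyldimethylsilyloxy)methyl]-7,11,15-trimethyl-16-(triethylsilyloxy)hexadeca-2,7,10,14-tetraen-1-ol
Product: 22 (2E,6S,7Z,10E,14E)-6-(tert-butyldimethylsilyloxy)-3-[(tert-butyldimethylsilyloxy)methyl]-7,11,15-trimethyl-16-(triethylsilyloxy)hexadeca-2,7,10,14-tetraenal
Conditions: MnO2, CH2Cl2, rt
Reagents that add atoms: none
Why: The only free hydroxyl is a primary allylic one, which MnO2 oxidises to the enal under neutral conditions that should preserve the alkene geometry.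

Step 14
Reactants: 22 (2E,6S,7Z,10E,14E)-6-(tert-butyldimethylsilyloxy)-3-[(tert-butyldimethylsilyloxy)methyl]-7,11,15-trimethyl-16-(triethylsilyloxy)hexadeca-2,7,10,14-tetraenal
Product: 23 (2E,6S,7Z,10E,14E)-6-(tert-butyldimethylsilyloxy)-3-[(tert-butyldimethylsilyloxy)methyl]-16-hydroxy-7,11,15-trimethylhexadeca-2,7,10,14-tetraenal
Conditions: HF·pyridine, pyridine, THF, −10 → 0 °C, monitored
Reagents that add atoms: none
Why: Under buffered HF a primary triethylsilyl ether is cleaved much faster than primary or secondary TBS ethers, and the enal tolerates the conditions.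

Step 15
Reactants: 23 (2E,6S,7Z,10E,14E)-6-(tert-butyldimethylsilyloxy)-3-[(tert-butyldimethylsilyloxy)methyl]-16-hydroxy-7,11,15-trimethylhexadeca-2,7,10,14-tetraenal
Product: 25 (2E,6S,7Z,10E,14E)-16-bromo-6-(tert-butyldimethylsilyloxy)-3-[(tert-butyldimethylsilyloxy)methyl]-7,11,15-trimethylhexadeca-2,7,10,14-tetraenal, via the corresponding C16 methanesulfonate 24 (not isolated)
Conditions: MsCl, Et3N, THF, −40 °C; then LiBr, −40 → 0 °C
Reagents that add atoms: lithium bromide [Li+].[Br-]
Why: Mesylation and SN2 bromide displacement convert the allylic alcohol into the bromide without reagents that attack the aldehyde; the bromo-enal is used at once.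

Step 16
Reactants: 25 (2E,6S,7Z,10E,14E)-16-bromo-6-(tert-butyldimethylsilyloxy)-3-[(tert-butyldimethylsilyloxy)methyl]-7,11,15-trimethylhexadeca-2,7,10,14-tetraenal
Product: 27 (1R,4E,7Z,9S,12E,14S)-9,20-bis(tert-butyldimethylsilyloxy)cembra-4,7,12,15-tetraen-14-ol, via the C16 allylchromium(III) dichloride 26 (not isolated)
Conditions: CrCl2 (excess), chiral oxazoline–sulfonamide ligand, Et3N, THF, rt; 25 added by syringe pump (final ca. 2 mM); aqueous work-up
Reagents that add atoms: none
Why: Cr(II) reduces the primary allylic bromide in two one-electron steps to the σ-allylchromium(III) species 26, which adds through its γ-carbon (C1) to the aldehyde carbon C14 in a closed six-membered chair transition state, the allylic transposition turning C15–C16 into the isopropenyl alkene (Nozaki–Hiyama–Kishi allylation). The closest known reaction type is the CrCl2-mediated allylic bromide–aldehyde macrocyclisation that gives 14-membered carbocycles carrying a vicinal hydroxyl/isopropenyl pair. The 14-membered carbocycle, the only ring, is closed in a 14-exo-trig mode by this C1–C14 bond (SE2′ at the allyl unit). C1 and C14 are set relative to each other by the chair, in which the C2 chain of the (E)-allyl unit and the C13 alkenyl group of the aldehyde both sit equatorial, giving the anti pair whatever the bromide geometry; their absolute sense relative to C9, (1R,14S), is to be imposed by the chiral ligand on chromium (reagent control, both antipodes of the ligand to be tried), the remote C9 silyloxy centre not being relied on. The step needs γ- over α-attack (14- versus 16-membered ring), 1,2- over 1,4-addition to the enal and cyclisation over oligomerisation: the cyclic transition state secures the first, the oxophilic allylchromium the second, and the two ring-cis alkenes (C7=C8 and C12=C13), which fold the chain, together with slow addition at high dilution the third.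

Step 17
Reactants: 27 (1R,4E,7Z,9S,12E,14S)-9,20-bis(tert-butyldimethylsilyloxy)cembra-4,7,12,15-tetraen-14-ol
Product: 28 (1R,4E,7Z,9S,12E,14S)-9-(tert-butyldimethylsilyloxy)cembra-4,7,12,15-tetraene-14,20-diol
Conditions: HF·pyridine, pyridine, THF, 0 °C → rt, monitored
Reagents that add atoms: none
Why: The primary allylic TBS ether at C20 should be cleaved well before the hindered secondary one at C9, which is flanked by the fully substituted C8.

Step 18
Reactants: 28 (1R,4E,7Z,9S,12E,14S)-9-(tert-butyldimethylsilyloxy)cembra-4,7,12,15-tetraene-14,20-diol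
Product: 29 (1R,4E,7Z,9S,12E,14S)-9-(tert-butyldimethylsilyloxy)cembra-4,7,12,15-tetraene-14,20-diyl diacetate
Conditions: Ac2O, Et3N, DMAP (cat.), CH2Cl2, 0 °C → rt
Reagents that add atoms: acetic anhydride CC(=O)OC(C)=O
Why: DMAP-catalysed acylation installs both acetates in one operation while C9 stays silylated; no stereocentre is involved.

Step 19
Reactants: 29 (1R,4E,7Z,9S,12E,14S)-9-(tert-butyldimethylsilyloxy)cembra-4,7,12,15-tetraene-14,20-diyl diacetate
Product: 30 CNP0097266.2 [(1R,4E,7Z,9S,12E,14S)-9-hydroxycembra-4,7,12,15-tetraene-14,20-diyl diacetate]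
Conditions: HF·pyridine, THF, 0 °C → rt
Reagents that add atoms: none
Why: Fluoride-mediated cleavage of the last silyl ether under mildly acidic conditions should spare both allylic acetates and exclude base-induced acetyl migration.

**Compound list**

1 | geranyl acetate | CC(C)=CCC/C(C)=C/COC(C)=O | starting material
2 | (2E,6E)-8-hydroxy-3,7-dimethylocta-2,6-dien-1-yl acetate | OC/C(C)=C/CC/C(C)=C/COC(C)=O | intermediate
3 | (2E,6E)-3,7-dimethyl-8-(triethylsilyloxy)octa-2,6-dien-1-yl acetate | CC[Si](CC)(CC)OC/C(C)=C/CC/C(C)=C/COC(C)=O | intermediate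
4 | (2E,6E)-3,7-dimethyl-8-(triethylsilyloxy)octa-2,6-dien-1-ol | CC[Si](CC)(CC)OC/C(C)=C/CC/C(C)=C/CO | intermediate
5 | (2E,6E)-3,7-dimethyl-8-(triethylsilyloxy)octa-2,6-dien-1-yl methanesulfonate | CC[Si](CC)(CC)OC/C(C)=C/CC/C(C)=C/COS(C)(=O)=O | intermediate (not isolated)
6 | [(2E,6E)-8-bromo-2,6-dimethylocta-2,6-dien-1-yl]oxy-triethylsilane | CC[Si](CC)(CC)OC/C(C)=C/CC/C(C)=C/CBr | intermediate
7 | trimethylsilylacetylene | C#C[Si](C)(C)C | starting material
8 | acrolein | C=CC=O | starting material
9 | lithium (trimethylsilyl)acetylide | [Li]C#C[Si](C)(C)C | intermediate (not isolated)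
10 | rac-5-(trimethylsilyl)pent-1-en-4-yn-3-ol | C[Si](C)(C)C#CC(O)C=C | intermediate
11 | (S)-5-(trimethylsilyl)pent-1-en-4-yn-3-ol | C[Si](C)(C)C#C[C@@H](O)C=C | intermediate
12 | (S)-pent-1-en-4-yn-3-ol | C#C[C@@H](O)C=C | intermediate
13 | (5S)-5-ethenyl-4-methyl-2,5-dihydro-1,2-oxamagnesole (cyclic alkenylmagnesium alkoxide) | C=C[C@@H]1O[Mg]C=C1C | intermediate (not isolated)
14 | (3S,4Z,7E,11E)-4,8,12-trimethyl-13-(triethylsilyloxy)trideca-1,4,7,11-tetraen-3-ol | CC[Si](CC)(CC)OC/C(C)=C/CC/C(C)=C/C/C=C(/C)[C@@H](O)C=C | intermediate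
15 | tert-butyldimethyl{[(3S,4Z,7E,11E)-4,8,12-trimethyl-13-(triethylsilyloxy)trideca-1,4,7,11-tetraen-3-yl]oxy}silane | CC[Si](CC)(CC)OC/C(C)=C/CC/C(C)=C/C/C=C(/C)[C@@H](O[Si](C)(C)C(C)(C)C)C=C | intermediate
16 | but-2-yne-1,4-diol | OCC#CCO | starting material
17 | 4-(tert-butyldimethylsilyloxy)but-2-yn-1-ol | OCC#CCO[Si](C)(C)C(C)(C)C | intermediate
18 | sodium 3-[(tert-butyldimethylsilyloxy)methyl]-2,2-bis(2-methoxyethoxy)-2,5-dihydro-1,2-oxaaluminol-2-uide (cyclic sodium alkenylalanate) | [Na+].COCCO[Al-]1(OCCOC)OCC=C1CO[Si](C)(C)C(C)(C)C | intermediate (not isolated)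
19 | (Z)-4-(tert-butyldimethylsilyloxy)-3-iodobut-2-en-1-ol | OC/C=C(\I)CO[Si](C)(C)C(C)(C)C | intermediate
20 | 9-[(3S,4Z,7E,11E)-3-(tert-butyldimethylsilyloxy)-4,8,12-trimethyl-13-(triethylsilyloxy)trideca-4,7,11-trien-1-yl]-9-borabicyclo[3.3.1]nonane | CC[Si](CC)(CC)OC/C(C)=C/CC/C(C)=C/C/C=C(/C)[C@@H](O[Si](C)(C)C(C)(C)C)CCB1C2CCCC1CCC2 | intermediate (not isolated)
21 | (2E,6S,7Z,10E,14E)-6-(tert-butyldimethylsilyloxy)-3-[(tert-butyldimethylsilyloxy)methyl]-7,11,15-trimethyl-16-(triethylsilyloxy)hexadeca-2,7,10,14-tetraen-1-ol | CC[Si](CC)(CC)OC/C(C)=C/CC/C(C)=C/C/C=C(/C)[C@@H](O[Si](C)(C)C(C)(C)C)CC/C(CO[Si](C)(C)C(C)(C)C)=C\CO | intermediate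
22 | (2E,6S,7Z,10E,14E)-6-(tert-butyldimethylsilyloxy)-3-[(tert-butyldimethylsilyloxy)methyl]-7,11,15-trimethyl-16-(triethylsilyloxy)hexadeca-2,7,10,14-tetraenal | CC[Si](CC)(CC)OC/C(C)=C/CC/C(C)=C/C/C=C(/C)[C@@H](O[Si](C)(C)C(C)(C)C)CC/C(CO[Si](C)(C)C(C)(C)C)=C\C=O | intermediate
23 | (2E,6S,7Z,10E,14E)-6-(tert-butyldimethylsilyloxy)-3-[(tert-butyldimethylsilyloxy)methyl]-16-hydroxy-7,11,15-trimethylhexadeca-2,7,10,14-tetraenal | OC/C(C)=C/CC/C(C)=C/C/C=C(/C)[C@@H](O[Si](C)(C)C(C)(C)C)CC/C(CO[Si](C)(C)C(C)(C)C)=C\C=O | intermediate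
24 | (2E,6E,9Z,11S,14E)-11-(tert-butyldimethylsilyloxy)-14-[(tert-butyldimethylsilyloxy)methyl]-2,6,10-trimethyl-16-oxohexadeca-2,6,9,14-tetraen-1-yl methanesulfonate | CS(=O)(=O)OC/C(C)=C/CC/C(C)=C/C/C=C(/C)[C@@H](O[Si](C)(C)C(C)(C)C)CC/C(CO[Si](C)(C)C(C)(C)C)=C\C=O | intermediate (not isolated)
25 | (2E,6S,7Z,10E,14E)-16-bromo-6-(tert-butyldimethylsilyloxy)-3-[(tert-butyldimethylsilyloxy)methyl]-7,11,15-trimethylhexadeca-2,7,10,14-tetraenal | BrC/C(C)=C/CC/C(C)=C/C/C=C(/C)[C@@H](O[Si](C)(C)C(C)(C)C)CC/C(CO[Si](C)(C)C(C)(C)C)=C\C=O | intermediate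
26 | [(2E,6E,9Z,11S,14E)-11-(tert-butyldimethylsilyloxy)-14-[(tert-butyldimethylsilyloxy)methyl]-2,6,10-trimethyl-16-oxohexadeca-2,6,9,14-tetraen-1-yl]chromium(III) dichloride (ligand and solvent on chromium omitted) | Cl[Cr](Cl)C/C(C)=C/CC/C(C)=C/C/C=C(/C)[C@@H](O[Si](C)(C)C(C)(C)C)CC/C(CO[Si](C)(C)C(C)(C)C)=C\C=O | intermediate (not isolated)
27 | (1R,4E,7Z,9S,12E,14S)-9,20-bis(tert-butyldimethylsilyloxy)cembra-4,7,12,15-tetraen-14-ol | C=C(C)[C@H]1CC/C(C)=C/C/C=C(/C)[C@@H](O[Si](C)(C)C(C)(C)C)CC/C(CO[Si](C)(C)C(C)(C)C)=C\[C@@H]1O | intermediate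
28 | (1R,4E,7Z,9S,12E,14S)-9-(tert-butyldimethylsilyloxy)cembra-4,7,12,15-tetraene-14,20-diol | C=C(C)[C@H]1CC/C(C)=C/C/C=C(/C)[C@@H](O[Si](C)(C)C(C)(C)C)CC/C(CO)=C\[C@@H]1O | intermediate
29 | (1R,4E,7Z,9S,12E,14S)-9-(tert-butyldimethylsilyloxy)cembra-4,7,12,15-tetraene-14,20-diyl diacetate | C=C(C)[C@H]1CC/C(C)=C/C/C=C(/C)[C@@H](O[Si](C)(C)C(C)(C)C)CC/C(COC(C)=O)=C\[C@@H]1OC(C)=O | intermediate
30 | CNP0097266.2 [(1R,4E,7Z,9S,12E,14S)-9-hydroxycembra-4,7,12,15-tetraene-14,20-diyl diacetate] | C=C(C)[C@H]1CC/C(C)=C/C/C=C(/C)[C@@H](O)CC/C(COC(C)=O)=C\[C@@H]1OC(C)=O | target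

**Step count**

Total: 19 steps. Longest linear sequence: 14 steps (steps 1–4, 8, 9, 12–19, from geranyl acetate).

**Steps most likely to fail, with fallbacks**

Step 16 (macrocyclisation). What may go wrong: the chiral chromium complex may not override the conformational preference of the folding chain, so the aldehyde faces are poorly discriminated and both anti diastereomers relative to C9 form; intermolecular coupling may also outrun ring closure. The fallback makes the C1–C14 bond between two fragments, where ligand-controlled chromium allylation is documented, and closes the ring at C11–C12 by a coupling that creates no stereocentre. It sets out from 15 and 19. The triethylsilyl ether of 15 is cleaved selectively (HF·pyridine/pyridine) to (2E,6E,9Z,11S)-11-(tert-butyldimethylsilyloxy)-2,6,10-trimethyltrideca-2,6,9,12-tetraen-1-ol F1, and an Appel reaction (CBr4, PPh3) gives the allylic bromide (3S,4Z,7E,11E)-13-bromo-3-(tert-butyldimethylsilyloxy)-4,8,12-trimethyltrideca-1,4,7,11-tetraene F2. Iodide 19 is oxidised with MnO2 to (Z)-4-(tert-butyldimethylsilyloxy)-3-iodobut-2-enal F3. Intermolecular Nozaki–Hiyama–Kishi allylation of F3 with F2 (CrCl2, the same chiral ligand, Et3N, THF; alkenyl iodides are inert to Cr(II) without nickel) should give the anti homoallylic alcohol (2Z,4R,5R,8E,11Z,13S)-1,13-bis(tert-butyldimethylsilyloxy)-2-iodo-8,12-dimethyl-5-(prop-1-en-2-yl)pentadeca-2,8,11,14-tetraen-4-ol F4. Hydroboration of its monosubstituted vinyl group with 9-BBN (2.0 equiv, the hydroxyl being taken up as its borinate; the isopropenyl group reacts far more slowly) gives the C11-boryl O-boryl species F5 (not isolated). Intramolecular B-alkyl Suzuki–Miyaura coupling (PdCl2(dppf), AsPh3, aq. K3PO4, DMF/THF, high dilution) then closes C11–C12 and, after aqueous work-up, comes back to the route at 27.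

Step 8 (carbomagnesiation/allylation). What may go wrong: methyl transfer from unconsumed MeMgBr to the bromide, SN2′ attack on the bromide, or sluggish allylation of the chelated alkenylmagnesium so that it is merely protonated on work-up. The fallback separates the two events and sets out from 12. The same copper-catalysed carbomagnesiation is quenched with iodine to give (1Z,3S)-1-iodo-2-methylpenta-1,4-dien-3-ol F6, which is silylated (TBSOTf, 2,6-lutidine) to its tert-butyldimethylsilyl ether F7. Iodine–lithium exchange (t-BuLi, Et2O, −78 °C) gives the alkenyllithium F8 (not isolated), and transmetalation with ZnBr2 gives the alkenylzinc bromide F9 (not isolated). Pd(PPh3)4-catalysed Negishi coupling with 6, which takes place at the unsubstituted allyl terminus with retention of both alkene geometries, comes back to the route at 15.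

Step 17 (selective C20 desilylation). What may go wrong: the rate difference between the primary C20 and the secondary C9 silyl ether may be too small, so that both are lost before acylation, or the allylic C9/C14 oxygen functions may ionise under acid. The fallback differentiates the hydroxyls by acylation instead of by deprotection and sets out from 27. Acetylation (Ac2O, DMAP, Et3N) gives (1R,4E,7Z,9S,12E,14S)-9,20-bis(tert-butyldimethylsilyloxy)cembra-4,7,12,15-tetraen-14-yl acetate F10. Excess HF·pyridine at rt removes both silyl groups to give (1R,4E,7Z,9S,12E,14S)-9,20-dihydroxycembra-4,7,12,15-tetraen-14-yl acetate F11. Acetyl chloride with 2,4,6-collidine in CH2Cl2 at −78 °C then acylates only the primary allylic hydroxyl and comes back to the route at 30.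

**Further compounds**

F1 | step 16 | (2E,6E,9Z,11S)-11-(tert-butyldimethylsilyloxy)-2,6,10-trimethyltrideca-2,6,9,12-tetraen-1-ol | OC/C(C)=C/CC/C(C)=C/C/C=C(/C)[C@@H](O[Si](C)(C)C(C)(C)C)C=C
F2 | step 16 | (3S,4Z,7E,11E)-13-bromo-3-(tert-butyldimethylsilyloxy)-4,8,12-trimethyltrideca-1,4,7,11-tetraene | BrC/C(C)=C/CC/C(C)=C/C/C=C(/C)[C@@H](O[Si](C)(C)C(C)(C)C)C=C
F3 | step 16 | (Z)-4-(tert-butyldimethylsilyloxy)-3-iodobut-2-enal | O=C/C=C(\I)CO[Si](C)(C)C(C)(C)C
F4 | step 16 | (2Z,4R,5R,8E,11Z,13S)-1,13-bis(tert-butyldimethylsilyloxy)-2-iodo-8,12-dimethyl-5-(prop-1-en-2-yl)pentadeca-2,8,11,14-tetraen-4-ol | C=C(C)[C@H]([C@@H](O)/C=C(\I)CO[Si](C)(C)C(C)(C)C)CC/C(C)=C/C/C=C(/C)[C@@H](O[Si](C)(C)C(C)(C)C)C=C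
F5 | step 16 | C11-(9-borabicyclo[3.3.1]nonan-9-yl) O14-(9-borabicyclo[3.3.1]nonan-9-yl) derivative of F4 | C=C(C)[C@H]([C@@H](OB1C2CCCC1CCC2)/C=C(\I)CO[Si](C)(C)C(C)(C)C)CC/C(C)=C/C/C=C(/C)[C@@H](O[Si](C)(C)C(C)(C)C)CCB1C2CCCC1CCC2
F6 | step 8 | (1Z,3S)-1-iodo-2-methylpenta-1,4-dien-3-ol | I/C=C(/C)[C@@H](O)C=C
F7 | step 8 | tert-butyl{[(1Z,3S)-1-iodo-2-methylpenta-1,4-dien-3-yl]oxy}dimethylsilane | I/C=C(/C)[C@@H](O[Si](C)(C)C(C)(C)C)C=C
F8 | step 8 | [(1Z,3S)-3-(tert-butyldimethylsilyloxy)-2-methylpenta-1,4-dien-1-yl]lithium | [Li]/C=C(/C)[C@@H](O[Si](C)(C)C(C)(C)C)C=C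
F9 | step 8 | [(1Z,3S)-3-(tert-butyldimethylsilyloxy)-2-methylpenta-1,4-dien-1-yl]zinc bromide | Br[Zn]/C=C(/C)[C@@H](O[Si](C)(C)C(C)(C)C)C=C
F10 | step 17 | (1R,4E,7Z,9S,12E,14S)-9,20-bis(tert-butyldimethylsilyloxy)cembra-4,7,12,15-tetraen-14-yl acetate | C=C(C)[C@H]1CC/C(C)=C/C/C=C(/C)[C@@H](O[Si](C)(C)C(C)(C)C)CC/C(CO[Si](C)(C)C(C)(C)C)=C\[C@@H]1OC(C)=O
F11 | step 17 | (1R,4E,7Z,9S,12E,14S)-9,20-dihydroxycembra-4,7,12,15-tetraen-14-yl acetate | C=C(C)[C@H]1CC/C(C)=C/C/C=C(/C)[C@@H](O)CC/C(CO)=C\[C@@H]1OC(C)=O
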